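**Assumption:** the target has no stereocentre and its prenyl alkene has no E/Z isomers. It is achiral, so "single enantiomer" needs no stereocontrol. The one transient stereocentre (compound 7) is racemic and is erased in the next step.

## Retrosynthetic overview
1. 11 ⇐ 10 (MOM removal) ⇐ 9 by aromatic Claisen. The C6–prenyl bond is delivered from O-5, whose only free ortho site is C6, and this also unmasks the chelated 5-OH.
2. 9 ⇐ 8 (semihydrogenation). The five prenyl carbons travel as a 1,1-dimethylpropargyl ether, which also protects O-5 and should tolerate the oxidant.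
3. 8 ⇐ 7 ⇐ 6. The C3–aryl bond comes from a biomimetic oxidative 1,2-aryl shift (C2→C3) of a chalcone, followed by O1–C2 closure. No cross-coupling or deoxybenzoin is used.
4. 6 ⇐ 3 + 5 (Claisen–Schmidt). 3 ⇐ desymmetrising mono-O-alkylation of symmetric 1 with 2, which fixes O-1 versus O-5, and therefore 6- versus 8-prenyl, in step 1.
5. Ring order: rings A and B are purchased. The pyranone C ring is the only ring built (step 5).

## Route

**Step 1**
Reactants: 1, 2',6'-dihydroxy-4'-methoxyacetophenone; 2, 3-chloro-3-methylbut-1-yne
Product: 3, 1-[2-hydroxy-4-methoxy-6-(2-methylbut-3-yn-2-yloxy)phenyl]ethanone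
Conditions: 2 (1.2 equiv), DBU (1.3 equiv), CuCl2·2H2O (1 mol %), MeCN, 0 °C → rt
Reagents that add atoms: 3-chloro-3-methylbut-1-yne, C#CC(C)(C)Cl
Why: Cu-catalysed propargylic etherification via a copper allenylidene, captured by the phenoxide at the tertiary carbon; the two OH groups of 1 are equivalent, so one product forms, and the remaining OH is more tightly chelated and resists a second alkylation.

**Step 2**
Reactants: 4, 2,4-dihydroxybenzaldehyde
Product: 5, 2,4-bis(methoxymethoxy)benzaldehyde
Conditions: NaH (2.5 equiv), MOMCl (2.5 equiv), DMF, 0 °C → rt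
Reagents that add atoms: chloromethyl methyl ether (MOMCl), COCCl
Why: Williamson-type O-alkylation; full deprotonation with NaH is needed to bring in the chelated 2-OH.

**Step 3**
Reactants: 3; 5
Product: 6, (E)-3-[2,4-bis(methoxymethoxy)phenyl]-1-[2-hydroxy-4-methoxy-6-(2-methylbut-3-yn-2-yloxy)phenyl]prop-2-en-1-one (chalcone)
Conditions: KOH (10 equiv), EtOH–H2O, rt, 48 h; cold AcOH to pH 6
Reagents that add atoms: none
Why: Claisen–Schmidt condensation with E1cB dehydration gives the thermodynamic E-enone; the MOM ethers and the propargyl ether (no propargylic H) are base-stable, and the phenolate keeps the chalcone open.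

**Step 4 (key step)**
Reactants: 6
Product: 7, (±)-2-[2,4-bis(methoxymethoxy)phenyl]-1-[2-hydroxy-4-methoxy-6-(2-methylbut-3-yn-2-yloxy)phenyl]-3,3-dimethoxypropan-1-one
Conditions: Tl(NO3)3·3H2O (1.1 equiv), MeOH–HC(OMe)3 (1:1), 0 °C, 20–30 min; solid NaHCO3, filter off TlNO3
Reagents that add atoms: methanol, CO (two MeO groups; HC(OMe)3, COC(OC)OC, is an equivalent source)
Why: McKillop–Taylor Tl(III) oxidative rearrangement of a chalcone: methoxythallation, then C–Tl heterolysis with phenonium-type 1,2-migration of the very electron-rich 2,4-dialkoxyphenyl group and MeOH capture of the oxocarbenium; donor B rings favour rearrangement over aurone formation and react fast, which should spare the hindered, inductively deactivated alkyne and the MOM ethers, and the new stereocentre is racemic and removed in step 5.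

**Step 5**
Reactants: 7
Product: 8, 3-[2,4-bis(methoxymethoxy)phenyl]-7-methoxy-5-(2-methylbut-3-yn-2-yloxy)-4H-chromen-4-one
Conditions: Cs2CO3 (1.5 equiv), dry DMF, 60 °C; AcOH-buffered work-up
Reagents that add atoms: none
Why: Proposed new method: base closure replaces the usual acid closure because acid would form an oxocarbenium that the 2'-OMOM oxygen can trap to give a 3-aroylbenzofuran; the doubly activated α-H allows E1cB loss of MeOH to a β-methoxyenone, and the 2-phenoxide then closes by 6-endo oxa-Michael addition and a second MeO⁻ expulsion, the closest known reaction types being carbonate-induced MeOH elimination from β-keto acetals and 2-methoxy-3-acyl-2,3-dihydrobenzofurans and the addition–elimination closure of o-hydroxyaryl enaminones to chromones.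

**Step 6**
Reactants: 8
Product: 9, 3-[2,4-bis(methoxymethoxy)phenyl]-7-methoxy-5-(2-methylbut-3-en-2-yloxy)-4H-chromen-4-one
Conditions: H2 (1 atm), Lindlar catalyst, quinoline, EtOAc, rt, stop at 1 equiv H2; filter through basic alumina and use directly
Reagents that add atoms: none
Why: Lindlar semihydrogenation of the terminal alkyne; the conjugated trisubstituted C2=C3 bond and the MOM ethers are inert to the poisoned catalyst.

**Step 7 (key step)**
Reactants: 9
Product: 10, 3-[2,4-bis(methoxymethoxy)phenyl]-5-hydroxy-7-methoxy-6-(3-methylbut-2-enyl)-4H-chromen-4-one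
Conditions: degassed PhMe, base-washed sealed tube, 110 °C
Reagents that add atoms: none
Why: Aromatic Claisen [3,3] rearrangement of a 1,1-dimethylallyl aryl ether gives the normal prenyl group directly; C4a is blocked, so C6 is the only ortho terminus, fast enolisation pre-empts a Cope shift to C8, and the new 5-OH···O=C4 chelate adds driving force.

**Step 8**
Reactants: 10
Product: 11, 7-O-methylluteone, 3-(2,4-dihydroxyphenyl)-5-hydroxy-7-methoxy-6-(3-methylbut-2-enyl)-4H-chromen-4-one
Conditions: 2 M aq HCl–MeOH (1:5), 50 °C, 1–2 h, monitored
Reagents that add atoms: none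
Why: Acid hydrolysis of aryl MOM acetals, the standard endgame for prenylflavonoids; chroman formation is slow because 7-O is methylated and the only neighbouring OH (5-OH) is tied up in the chelate.

## Compound list
| No. | Name | SMILES | Role |
|---|---|---|---|
| 1 | 2',6'-dihydroxy-4'-methoxyacetophenone | CC(=O)c1c(O)cc(OC)cc1O | starting material |
| 2 | 3-chloro-3-methylbut-1-yne | C#CC(C)(C)Cl | starting material |
| 3 | mono(1,1-dimethylpropargyl) ether of 1 | CC(=O)c1c(O)cc(OC)cc1OC(C)(C)C#C | intermediate |
| 4 | 2,4-dihydroxybenzaldehyde | O=Cc1ccc(O)cc1O | starting material |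
| 5 | 2,4-bis(methoxymethoxy)benzaldehyde | COCOc1ccc(C=O)c(OCOC)c1 | intermediate |
| 6 | (E)-chalcone | COCOc1ccc(/C=C/C(=O)c2c(O)cc(OC)cc2OC(C)(C)C#C)c(OCOC)c1 | intermediate |
| 7 | rearranged β-keto dimethyl acetal (racemic) | COCOc1ccc(C(C(OC)OC)C(=O)c2c(O)cc(OC)cc2OC(C)(C)C#C)c(OCOC)c1 | intermediate |
| 8 | 5-O-(1,1-dimethylpropargyl) isoflavone | COCOc1ccc(-c2coc3cc(OC)cc(OC(C)(C)C#C)c3c2=O)c(OCOC)c1 | intermediate |
| 9 | 5-O-(1,1-dimethylallyl) isoflavone | COCOc1ccc(-c2coc3cc(OC)cc(OC(C)(C)C=C)c3c2=O)c(OCOC)c1 | intermediate |
| 10 | 2',4'-di-O-MOM-7-O-methylluteone | COCOc1ccc(-c2coc3cc(OC)c(CC=C(C)C)c(O)c3c2=O)c(OCOC)c1 | intermediate |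
| 11 | 7-O-methylluteone (achiral) | COc1cc2occ(-c3ccc(O)cc3O)c(=O)c2c(O)c1CC=C(C)C | target |

## Step count
- **Total steps:** 8
- **Longest linear sequence:** 7 (1 → 3 → 6 → 7 → 8 → 9 → 10 → 11)

## Steps most likely to fail
1. **Step 4.** Tl(III) may oxidise or hydrate the alkyne, or the HNO3 released may strip the MOM groups.
   Fallback: abandon the aryl shift. Convert 3 to its enaminone with DMF-DMA, iodocyclise with I2 to the 3-iodochromone, and use Suzuki coupling with 2,4-bis(methoxymethoxy)phenylboronic acid. This intercepts 8.
2. **Step 5.** The unprecedented base closure may stall at the β-methoxyenone or open the ring.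
   Fallback: form the O1–C2 bond first. Cyclise chalcone 6 to the 5-alkoxyflavanone (NaOAc, EtOH), then run the 2,3-aryl shift on the flavanone with Koser's reagent, PhI(OH)OTs. This gives 8 directly by proton loss, with no acetal to close.
3. **Step 7.** The tertiary allyl ether may ionise and lose isoprene instead of rearranging.
   Fallback: build the C6 side chain in two C–C events. Take the resulting 5-OH isoflavone, O-allylate it, run the thermal Claisen to the 6-allyl compound (about 190 °C), and convert allyl to prenyl by cross-metathesis with 2-methylbut-2-ene (Grubbs II). This gives 10.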